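**Retrosynthetic overview**
- Feature: number the C19 chain from the pentyl methyl. The oxolane is then O/C6/C7/C8/C9, and oxygen sits on C6, C7, C9 and C10 on either side of the single methylene C8. This pattern is what a skipped Z,Z-diene leaves after two epoxidations. C1–C18 and the C7–O bond (S) are already present in (+)-vernolic acid.
- Last disconnection: the C10 laurate is cut back to the 7,10-diol and vinyl laurate (site-selective lipase acylation).
- Key disconnection: the ring bonds O–C6 and O–C9 are cut together, giving the pseudo-C2 cis,cis-6,7:9,10-diepoxide and one molecule of water. The only ring of the target closes here, by enzymatic opening at C6 followed by 5-exo attack of the new C6 hydroxyl on C9.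
- Precursor: C18=C19 comes from Wittig methylenation of the C18 aldehyde, and the aldehyde comes from the methyl ester. The C9–C10 oxirane comes from peracid epoxidation of methyl vernolate, which is done first so that no second alkene competes.

Key step: step 5

Remarks on the chemistry
- Assumption: (+)-vernolic acid of natural (12S,13R) configuration is bought as such or freed from commercial Vernonia seed oil, and is taken as enantiopure.
- Numbering: compounds 1–7 use fatty-acid numbering and 9–14 use target numbering. Acid C13 = target C6, C12 = C7, C11 = C8, C10 = C9, C9 = C10, C1 = C18.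
- Assignment in step 2: in 5 the two protons of the methylene between the oxiranes are related by a local C2 axis and should be nearly equivalent in the NMR spectrum. In the other (pseudo-meso) diastereomer they are diastereotopic and should be clearly distinct.

Step 1
Reactants: 1 (+)-vernolic acid, (9Z,12S,13R)-12,13-epoxyoctadec-9-enoic acid; 2 methyl iodide
Product: 3 methyl vernolate, methyl (9Z,12S,13R)-12,13-epoxyoctadec-9-enoate
Conditions: MeI (1.5 equiv), K2CO3 (1.5 equiv), DMF, rt
Reagents that add atoms: methyl iodide, CI
Why: O-alkylation of the carboxylate (SN2 on methyl iodide) runs under mild base, so the acid-labile oxirane, the Z-alkene and both stereocentres stay untouched, which an acid-catalysed esterification could not guarantee.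

Step 2
Reactants: 3 methyl vernolate; 4 mCPBA
Product: 5 methyl (9R,10S,12S,13R)-9,10:12,13-diepoxyoctadecanoate (both oxiranes cis)
Conditions: mCPBA (1.1 equiv), CH2Cl2, 0 °C; aq Na2S2O3/NaHCO3 wash; chromatography on Et3N-deactivated SiO2 to remove the other cis,cis-diastereomer
Reagents that add atoms: mCPBA, OOC(=O)c1cccc(Cl)c1
Why: The Prilezhaev epoxidation transfers oxygen in a concerted syn manner, so the Z-alkene can only give a cis-oxirane and the existing oxirane and ester are left alone; the distant stereocentres bias the faces little, so both cis,cis-diastereomers are expected and the new 9R,10S centres of 5 are secured by chromatographic separation at this stage, where the polar ester helps and no terminal alkene competes.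

Step 3
Reactants: 5 methyl (9R,10S,12S,13R)-9,10:12,13-diepoxyoctadecanoate
Product: 7 (9R,10S,12S,13R)-9,10:12,13-diepoxyoctadecanal, via aluminium hemiacetal 6 (not isolated)
Conditions: DIBAL-H (1.1 equiv), toluene, −78 °C; MeOH quench at −78 °C, aq Rochelle salt, rt
Reagents that add atoms: none
Why: In this partial ester reduction with DIBAL-H the tetrahedral aluminium hemiacetal persists at −78 °C until the quench, so the aldehyde appears only on work-up, and 1,2-dialkyl oxiranes are not opened by about one equivalent of the hydride at this temperature.

Step 4
Reactants: 7 (9R,10S,12S,13R)-9,10:12,13-diepoxyoctadecanal; 8 methyltriphenylphosphonium bromide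
Product: 9 (6R,7S,9S,10R)-6,7:9,10-diepoxynonadec-18-ene
Conditions: Ph3PCH3Br (1.5 equiv), KOtBu (1.4 equiv), THF, 0 °C; then 7, −78 to 0 °C
Reagents that add atoms: methyltriphenylphosphonium bromide, C[P+](c1ccccc1)(c1ccccc1)c1ccccc1.[Br-]
Why: Wittig methylenation with the non-stabilised ylide, made with a potassium base so that no Lewis acidic lithium halide is present, converts the aldehyde into the terminal alkene far faster than the ylide can attack dialkyl oxiranes, and no stereocentre is involved.

Step 5
Reactants: 9 (6R,7S,9S,10R)-6,7:9,10-diepoxynonadec-18-ene; 10 water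
Product: 12 (6S,7S,9R,10R)-6,9-epoxynonadec-18-ene-7,10-diol, via epoxy diol 11 (not isolated)
Conditions: epoxide hydrolase (α/β-fold, S,S-diol-forming, picked from a panel; cell-free extract or lyophilised cells), Tris-HCl 50 mM pH 8.0, 5% v/v DMSO, 30 °C; EtOAc extraction
Reagents that add atoms: water, O
Why: The hydrolase holds the C6–C7 oxirane between its acidic tyrosines while its aspartate attacks C6 from the back, and hydrolysis of the alkyl-enzyme ester at the acyl carbon releases the (6S,7S)-threo diol 11, so the net event is anti addition of one water with inversion at C6 and retention at C7. The C6 hydroxyl of 11 then opens the C9–C10 oxirane at C9 with inversion in a 5-exo-tet closure that forms the oxolane O/C6/C7/C8/C9 and frees the C10 hydroxyl, whereas the 5-endo path of the C7 hydroxyl to C10 and the 6-endo path of the C6 hydroxyl to C10 cannot reach the backside trajectory as easily. The closest known reaction type is the epoxide-hydrolase-triggered hydrolysis and cyclisation cascade of methylene-interrupted cis,cis-bis-epoxides to hydroxylated oxolanes, in which ring closure follows the enzymatic opening without a second catalyst. C6 (R to S) is set by the enzymatic backside attack and C9 (S to R) by the intramolecular SN2 opening, while C7 (S) is carried from vernolic acid and C10 (R) from step 2, so two cis-oxiranes each opened once give both threo pairs, the 2,5-trans ring and the pentyl group cis to the C7 hydroxyl. One of four oxirane carbons must be attacked: in 9 the outer carbons C6 and C10 are both R and the inner carbons C7 and C9 both S, so an enzyme that attacks R-configured carbons (the less common sense, hence the panel) is confined to the outer positions, and the inner ones are in addition more crowded and inductively deactivated by the neighbouring oxirane. Between C6 and C10 only chain lengths differ (5 and 12 carbons flank the C6–C7 oxirane, 9 and 8 flank the C9–C10 oxirane), so the enzyme is selected for a substrate tunnel with one short arm that accepts pentyl but not the non-8-enyl chain, because attack at C10 would place the ring on C7–C10.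

Step 6
Reactants: 12 (6S,7S,9R,10R)-6,9-epoxynonadec-18-ene-7,10-diol; 13 vinyl laurate
Product: 14 target, (1R)-1-[(2R,4S,5S)-4-hydroxy-5-pentyloxolan-2-yl]dec-9-en-1-yl dodecanoate
Conditions: immobilised Burkholderia cepacia lipase, vinyl laurate (3 equiv), MTBE, 4 Å MS, 40 °C
Reagents that add atoms: vinyl laurate, C=COC(=O)CCCCCCCCCCC
Why: Lipase-catalysed irreversible transesterification with an enol ester is a known way to acylate one secondary hydroxyl of a diol, and here the C10 carbinol lies on the flexible chain and has the R sense favoured by the Kazlauskas rule with the oxolane as the large group, whereas the C7 hydroxyl has the opposite sense and is flanked by the cis pentyl group, and no stereocentre is touched.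

**Compound list**
1 | (+)-vernolic acid, (9Z,12S,13R)-12,13-epoxyoctadec-9-enoic acid | CCCCC[C@H]1O[C@H]1C/C=C\CCCCCCCC(=O)O | starting material
2 | methyl iodide | CI | starting material
3 | methyl (9Z,12S,13R)-12,13-epoxyoctadec-9-enoate | CCCCC[C@H]1O[C@H]1C/C=C\CCCCCCCC(=O)OC | intermediate
4 | mCPBA, 3-chloroperoxybenzoic acid | OOC(=O)c1cccc(Cl)c1 | starting material
5 | methyl (9R,10S,12S,13R)-9,10:12,13-diepoxyoctadecanoate | COC(=O)CCCCCCC[C@H]1O[C@H]1C[C@@H]1O[C@@H]1CCCCC | intermediate
6 | diisobutylaluminium methyl hemiacetal of 7 (hemiacetal carbon undefined) | COC(O[Al](CC(C)C)CC(C)C)CCCCCCC[C@H]1O[C@H]1C[C@@H]1O[C@@H]1CCCCC | intermediate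
7 | (9R,10S,12S,13R)-9,10:12,13-diepoxyoctadecanal | O=CCCCCCCC[C@H]1O[C@H]1C[C@@H]1O[C@@H]1CCCCC | intermediate
8 | methyltriphenylphosphonium bromide | C[P+](c1ccccc1)(c1ccccc1)c1ccccc1.[Br-] | starting material
9 | (6R,7S,9S,10R)-6,7:9,10-diepoxynonadec-18-ene | C=CCCCCCCC[C@H]1O[C@H]1C[C@@H]1O[C@@H]1CCCCC | intermediate
10 | water | O | starting material
11 | (6S,7S,9S,10R)-9,10-epoxynonadec-18-ene-6,7-diol | C=CCCCCCCC[C@H]1O[C@H]1C[C@H](O)[C@@H](O)CCCCC | intermediate
12 | (6S,7S,9R,10R)-6,9-epoxynonadec-18-ene-7,10-diol | C=CCCCCCCC[C@@H](O)[C@H]1C[C@H](O)[C@H](CCCCC)O1 | intermediate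
13 | vinyl laurate | C=COC(=O)CCCCCCCCCCC | starting material
14 | (6S,7S,9R,10R)-7-hydroxy-6,9-epoxynonadec-18-en-10-yl dodecanoate | C=CCCCCCCC[C@@H](OC(=O)CCCCCCCCCCC)[C@H]1C[C@H](O)[C@H](CCCCC)O1 | target

Total step count: 6. Longest linear sequence: 6 (1 → 3 → 5 → 7 → 9 → 12 → 14).

**Steps most likely to fail**

1. Step 5.
   - What may go wrong: the hydrolase may open the C9–C10 oxirane at C10 as readily as the C6–C7 oxirane at C6, since the two sites differ only in chain length. It may also attack the S-configured inner carbons, as many wild-type enzymes prefer. Finally, it may turn over the very lipophilic substrate so slowly that unselective background opening takes over.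
   - Fallback (sets out from 3, comes back at 11): the two C–O bonds are made in separate operations, so that the enzyme never meets two oxiranes.
   - Methyl vernolate 3 is reduced with DIBAL-H in toluene at −78 °C to (9Z,12S,13R)-12,13-epoxyoctadec-9-enal F1. This is methylenated with Ph3P=CH2 in THF to (6R,7S,9Z)-6,7-epoxynonadeca-9,18-diene F2.
   - The mono-oxirane F2 is given to the hydrolase, which now only has to choose between the R-configured C6 and the S-configured C7. Hydrolases make this kind of choice in enantioconvergent hydrolyses of cis-dialkyl oxiranes. The product should be (6S,7S,9Z)-nonadeca-9,18-diene-6,7-diol F3.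
   - One equivalent of mCPBA in CH2Cl2 at 0 °C should epoxidise the internal Z-alkene in preference to the terminal one. It gives 11 together with (6S,7S,9R,10S)-9,10-epoxynonadec-18-ene-6,7-diol F4.
   - Both close by the same 5-exo opening (trace CSA if needed). 11 goes to 12 as in step 5, and F4 goes to the 2,5-cis isomer (6S,7S,9S,10S)-6,9-epoxynonadec-18-ene-7,10-diol F5, which is removed by chromatography.

2. Step 6.
   - What may go wrong: there may be no turnover, because both groups on C10 are large for the alcohol pocket. Acyl transfer may also go to the ring hydroxyl.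
   - Fallback (sets out from 12, comes back at 14): enzymatic site control is given up for an unselective chemical monoacylation with recycling.
   - 12 is treated with lauric acid (1 equiv), EDC and DMAP in CH2Cl2 at 0 °C. 14 is then separated by chromatography from (6S,7S,9R,10R)-10-hydroxy-6,9-epoxynonadec-18-en-7-yl dodecanoate F6 and from (6S,7S,9R,10R)-6,9-epoxynonadec-18-ene-7,10-diyl didodecanoate F7.
   - F6 and F7 are methanolysed (K2CO3, MeOH, rt) back to 12 and resubmitted. Acyl migration is not expected, because the two oxygens are held trans across the ring.

3. Step 2.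
   - What may go wrong: poor facial selectivity wastes much of the material, and two diastereomers that differ only in relative configuration across one methylene may separate incompletely.
   - Fallback (sets out from 1, comes back at 5): the face is chosen by an enzyme instead of by chromatography.
   - The free acid 1 is epoxidised with a plant seed peroxygenase (oat or soybean type) and cumene hydroperoxide in phosphate buffer pH 7 at 25 °C. This enzyme class is known to favour the 9R,10S oxirane at the 9,10-cis double bond of C18 acids.
   - The product should be (9R,10S,12S,13R)-9,10:12,13-diepoxyoctadecanoic acid F8, which is methylated with MeI/K2CO3 in DMF as in step 1 to give 5.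

**Further compounds**
F1 | step 5 | (9Z,12S,13R)-12,13-epoxyoctadec-9-enal | CCCCC[C@H]1O[C@H]1C/C=C\CCCCCCCC=O
F2 | step 5 | (6R,7S,9Z)-6,7-epoxynonadeca-9,18-diene | CCCCC[C@H]1O[C@H]1C/C=C\CCCCCCCC=C
F3 | step 5 | (6S,7S,9Z)-nonadeca-9,18-diene-6,7-diol | CCCCC[C@H](O)[C@@H](O)C/C=C\CCCCCCCC=C
F4 | step 5 | (6S,7S,9R,10S)-9,10-epoxynonadec-18-ene-6,7-diol | C=CCCCCCCC[C@@H]1O[C@@H]1C[C@H](O)[C@@H](O)CCCCC
F5 | step 5 | (6S,7S,9S,10S)-6,9-epoxynonadec-18-ene-7,10-diol | C=CCCCCCCC[C@H](O)[C@@H]1C[C@H](O)[C@H](CCCCC)O1
F6 | step 6 | (6S,7S,9R,10R)-10-hydroxy-6,9-epoxynonadec-18-en-7-yl dodecanoate | C=CCCCCCCC[C@@H](O)[C@H]1C[C@H](OC(=O)CCCCCCCCCCC)[C@H](CCCCC)O1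
F7 | step 6 | (6S,7S,9R,10R)-6,9-epoxynonadec-18-ene-7,10-diyl didodecanoate | C=CCCCCCCC[C@@H](OC(=O)CCCCCCCCCCC)[C@H]1C[C@H](OC(=O)CCCCCCCCCCC)[C@H](CCCCC)O1
F8 | step 2 | (9R,10S,12S,13R)-9,10:12,13-diepoxyoctadecanoic acid | OC(=O)CCCCCCC[C@H]1O[C@H]1C[C@@H]1O[C@@H]1CCCCC
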